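**Retrosynthetic overview**

1. Target 29 ← saponification and ketone methylenation of the macrocyclic keto ester 27.
2. 27 ← ring closure at C4–C5 by an intramolecular SN2′ attack of a cyclopropanol-derived zinc/copper homoenolate (the nucleophilic β-carbon of the future ring ketone) on a 2-(bromomethyl)enoate. This one step closes the ten-membered ring, sets C4 and unveils both the C7 ketone and the acrylate.
3. Acceptor arm ← propargyl group → aldehyde → Morita–Baylis–Hillman adduct → allylic bromide; isopropenyl ← carboxyl group left by a Wolff ring contraction.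
4. Cyclobutane ← photochemical Wolff contraction of a 2,2,3-trisubstituted cyclopentanone, itself from Cu-catalysed asymmetric conjugate addition/propargylation of 2-methylcyclopent-2-enone.
5. Ring order: cyclopropane (temporary homoenolate precursor, asymmetric Kulinkovich) → cyclobutane (contraction of the purchased five-ring) → ten-membered ring last.

**Assumption:** 6-bromo-2-methylhex-2-ene, TADDOL and the Cu ligands are taken as catalogue items; where the sense of induction of a chiral controller is not certain, the enantiomer that leads to the drawn configuration is chosen after a first run.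

**Abbreviations used in names:** R^A = 2-[(1R,2R)-1-(tert-butyldimethylsilyloxy)-2-(3-methylbut-2-en-1-yl)cyclopropyl]ethyl; R^B = the same group with free OH. The spatial arrangement is that of 4 and 5; the C1 descriptor changes from S to R only through CIP priorities.

**Step 1**
Reactants: 1 methyl 3-chloropropanoate; 2 6-bromo-2-methylhex-2-ene
Product: 4 (1S,2R)-1-(2-chloroethyl)-2-(3-methylbut-2-en-1-yl)cyclopropan-1-ol, via Grignard reagent 3 (not isolated)
Conditions: 2, Mg, THF, 40 °C; added over 3 h to 1 and pre-formed titanium bis(TADDOLate) (1.0 equiv) of the handedness that delivers (1S,2R)-4, THF, 0 °C → rt; aq NH4Cl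
Reagents that add atoms: magnesium, [Mg] (in 3 only)
Why: Kulinkovich cyclopropanation, in which the titanacyclopropane from 3 adds twice to the ester carbonyl to give the cis-1,2-dialkylcyclopropanol, with the stoichiometric chiral titanium TADDOLate fixing the absolute configuration at C2 (the later prenyl-bearing C6 of the target; about 70–85% ee is typical, the minor series being removed later as a diastereomer).

**Step 2**
Reactants: 4
Product: 5 tert-butyl{[(1S,2R)-1-(2-chloroethyl)-2-(3-methylbut-2-en-1-yl)cyclopropyl]oxy}dimethylsilane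
Conditions: TBSOTf, 2,6-lutidine, CH2Cl2, −78 → 0 °C
Reagents that add atoms: tert-butyldimethylsilyl trifluoromethanesulfonate, CC(C)(C)[Si](C)(C)OS(=O)(=O)C(F)(F)F
Why: Silyl triflate silylation of the tertiary cyclopropanol gives a siloxycyclopropane that tolerates the Grignard, amide-base, photochemical and organolithium steps that follow; no stereocentre is touched.

**Step 3**
Reactants: 5; 6 2-methylcyclopent-2-en-1-one; 7 3-bromoprop-1-yne
Product: 10 (2S,3R)-2-methyl-2-(prop-2-yn-1-yl)-3-R^A-cyclopentan-1-one, via Grignard reagent 8 (not isolated), via magnesium enolate 9 (not isolated)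
Conditions: 5, Mg (I2-activated), 2-MeTHF, 45 °C; 6, Cu(OTf)2 (5 mol%), chiral hydroxyalkyl-NHC precursor (6 mol%), Et2O/2-MeTHF, −30 → 0 °C; then 7, DMPU, −30 °C → rt
Reagents that add atoms: magnesium, [Mg] (in 8 and 9 only)
Why: Cu/NHC-catalysed asymmetric conjugate addition of a Grignard reagent to an α-substituted cyclopentenone sets C3 under catalyst control, and the magnesium enolate is then propargylated anti to the new C3 chain, which gives the quaternary C2 with methyl cis to the chain.

**Step 4**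
Reactants: 10
Product: 12 (2S,3R)-5-diazo-2-methyl-2-(prop-2-yn-1-yl)-3-R^A-cyclopentan-1-one, via trifluoroacetyl ketone 11 (not isolated)
Conditions: LiHMDS (1.1 equiv), THF, −78 °C; CF3CO2CH2CF3; aq NH4Cl; then MsN3, Et3N, H2O (1 equiv), MeCN, rt
Reagents that add atoms: 2,2,2-trifluoroethyl trifluoroacetate, O=C(OCC(F)(F)F)C(F)(F)F (its acyl group is in 11 only); methanesulfonyl azide, CS(=O)(=O)N=[N+]=[N-]
Why: Detrifluoroacetylative diazo transfer (Danheiser) at C5, the only enolisable position because C2 is quaternary; the ketone is deprotonated in preference to the alkyne C–H and no stereocentre is affected.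

**Step 5**
Reactants: 12
Product: 14 (2S,3R)-2-methyl-2-(prop-2-yn-1-yl)-3-R^A-cyclobutane-1-carboxylic acid (both C1 epimers), via ketene 13 (not isolated)
Conditions: hν (medium-pressure Hg lamp, Pyrex), THF/H2O 4:1, 0 °C → rt
Reagents that add atoms: water, O
Why: Photochemical Wolff rearrangement, in which the quaternary carbon migrates with retention from the carbonyl to the carbene carbon, contracting the ring to the cyclobutane; the ketene is hydrated to the acid and the new C1 centre is formed unselectively and corrected in step 6.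

**Step 6**
Reactants: 14
Product: 16 1-[(1S,2S,3R)-2-methyl-2-(prop-2-yn-1-yl)-3-R^A-cyclobutyl]ethan-1-one, via trilithium diolate 15 (not isolated)
Conditions: MeLi (4.5 equiv), Et2O, 0 °C → rt; inverse quench into cold aq NH4Cl; crude product with NaOMe (0.3 equiv), MeOH, rt; chromatography (minor C1 epimer recycled)
Reagents that add atoms: methyllithium, [Li]C
Why: Addition of methyllithium to the lithium carboxylate stops at the gem-diolate and gives the methyl ketone on work-up, and base equilibration of the α-centre favours the isomer with acetyl cis-1,3 to the C3 arm and cis to the C2 methyl, in which all three large groups are pseudo-equatorial.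

**Step 7**
Reactants: 16
Product: 17 (1R,2S,3R)-2-methyl-1-(prop-1-en-2-yl)-2-(prop-2-yn-1-yl)-3-R^A-cyclobutane
Conditions: Ph3PCH3Br (2.5 equiv), KHMDS (2.3 equiv), THF, 0 → 45 °C
Reagents that add atoms: methyltriphenylphosphonium bromide, C[P+](c1ccccc1)(c1ccccc1)c1ccccc1.[Br-]
Why: Wittig methylenation of the hindered methyl ketone installs the isopropenyl group and locks the C1 configuration; an excess of phosphonium salt leaves no free base that could isomerise the propargyl group.

**Step 8**
Reactants: 17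
Product: 19 3-[(1S,2R,4R)-1-methyl-2-(prop-1-en-2-yl)-4-R^A-cyclobutyl]propanal, via alkenylborane 18 (not isolated)
Conditions: disiamylborane (from BH3·THF and 2-methylbut-2-ene, 1.3 equiv), THF, 0 °C; then 30% H2O2, pH 7 phosphate buffer, 0 °C → rt
Reagents that add atoms: disiamylborane, CC(C)C(C)BC(C)C(C)C (in 18 only); hydrogen peroxide, OO
Why: Anti-Markovnikov hydroboration of the terminal alkyne by a hindered dialkylborane is much faster than reaction at the 1,1-disubstituted and trisubstituted alkenes, and buffered oxidation of the alkenylborane gives the aldehyde.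

**Step 9**
Reactants: 19; 20 methyl acrylate
Product: 22 methyl 3-hydroxy-2-methylidene-5-[(1S,2R,4R)-1-methyl-2-(prop-1-en-2-yl)-4-R^B-cyclobutyl]pentanoate (C3 epimers), via silyl ether adduct 21 (not isolated)
Conditions: DABCO (1.0 equiv), 20 (10 equiv), MeOH, rt, 5 d; concentrate; TBAF/AcOH (1:1), THF, 0 °C → rt
Reagents that add atoms: none
Why: Morita–Baylis–Hillman reaction of the unhindered aldehyde with methyl acrylate, followed in the same flask by buffered fluoride cleavage of the cyclopropyl silyl ether; the carbinol centre is an irrelevant mixture because it is destroyed in step 10.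

**Step 10**
Reactants: 22
Product: 24 methyl (2Z)-2-(bromomethyl)-5-[(1S,2R,4R)-1-methyl-2-(prop-1-en-2-yl)-4-R^B-cyclobutyl]pent-2-enoate, via allylic mesylate 23 (not isolated)
Conditions: MsCl (1.1 equiv), iPr2NEt, CH2Cl2, −30 °C; then LiBr, THF, 0 °C → rt
Reagents that add atoms: methanesulfonyl chloride, CS(=O)(=O)Cl (in 23 only); lithium bromide, [Li+].[Br-]
Why: The activated secondary allylic alcohol is mesylated much faster than the tertiary cyclopropanol, and SN2′ displacement by bromide gives the thermodynamically preferred (Z)-2-(bromomethyl)enoate; the non-nucleophilic base avoids quaternisation of the allylic bromide.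

**Step 11**
Reactants: 24
Product: 27 methyl 2-[(1S,4S,6R,10R,12R)-1-methyl-6-(3-methylbut-2-en-1-yl)-7-oxo-12-(prop-1-en-2-yl)bicyclo[8.2.0]dodecan-4-yl]prop-2-enoate, via zinc cyclopropanolate 25 (not isolated), via zinc homoenolate 26 (not isolated)
Conditions: 24 added by syringe pump (12 h) to Et2Zn (2.5 equiv), CuTC (20 mol%), chiral phosphoramidite (24 mol%), THF/DMA, final 1 mM, 0 → 25 °C; aq NH4Cl
Reagents that add atoms: diethylzinc, CC[Zn]CC (in 25 and 26 only)
Why: Proposed new method: homoenolate SN2′ allylic alkylation run as a macrocyclisation, in which Et2Zn forms the zinc cyclopropanolate, this opens at the less substituted C–C bond to the β-zincio ketone with the prenyl-bearing carbon untouched (C6 is R from step 1), and Cu(I)/phosphoramidite delivers this nucleophilic β-carbon anti-SN2′ to the γ-carbon of the bromomethyl enoate, closing the ten-membered ring, expelling bromide to leave the acrylate and setting C4 (S) under ligand control reinforced by the 1,3-anti preference relative to the prenyl group; the closest known reactions are the intermolecular Cu-catalysed SN2′ allylation of cyclopropanol-derived zinc homoenolates and Cu/phosphoramidite-catalysed enantioselective SN2′ additions of organozincs to Baylis–Hillman-derived allylic halides.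

**Step 12**
Reactants: 27
Product: 28 methyl 2-[(1S,4S,6R,10R,12R)-1-methyl-7-methylidene-6-(3-methylbut-2-en-1-yl)-12-(prop-1-en-2-yl)bicyclo[8.2.0]dodecan-4-yl]prop-2-enoate
Conditions: Zn, CH2Br2, TiCl4 (pre-formed Lombardo reagent), THF/CH2Cl2, 0 °C → rt
Reagents that add atoms: dibromomethane, BrCBr
Why: Takai–Lombardo methylenation is non-basic, so the α-stereocentre C6 is not epimerised, and it is selective for the ketone over the acrylate ester.

**Step 13**
Reactants: 28
Product: 29 2-[(1S,4S,6R,10R,12R)-1-methyl-7-methylidene-6-(3-methylbut-2-en-1-yl)-12-(prop-1-en-2-yl)bicyclo[8.2.0]dodecan-4-yl]prop-2-enoic acid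
Conditions: LiOH·H2O (5 equiv), THF/MeOH/H2O 3:1:1, rt; 1 M HCl to pH 3
Reagents that add atoms: lithium hydroxide, [Li+].[OH-]
Why: Saponification of the α-substituted acrylate methyl ester under mild conditions that leave the allylic C4 centre and the four alkenes untouched.

**Compound list**

1 | methyl 3-chloropropanoate | COC(=O)CCCl | starting material
2 | 6-bromo-2-methylhex-2-ene | CC(C)=CCCCBr | starting material
3 | (5-methylhex-4-en-1-yl)magnesium bromide | CC(C)=CCCC[Mg]Br | intermediate
4 | (1S,2R)-1-(2-chloroethyl)-2-(3-methylbut-2-en-1-yl)cyclopropan-1-ol (alkyl groups cis) | CC(C)=CC[C@@H]1C[C@]1(O)CCCl | intermediate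
5 | tert-butyl{[(1S,2R)-1-(2-chloroethyl)-2-(3-methylbut-2-en-1-yl)cyclopropyl]oxy}dimethylsilane | CC(C)=CC[C@@H]1C[C@]1(O[Si](C)(C)C(C)(C)C)CCCl | intermediate
6 | 2-methylcyclopent-2-en-1-one | CC1=CCCC1=O | starting material
7 | 3-bromoprop-1-yne | C#CCBr | starting material
8 | {2-[(1S,2R)-1-(tert-butyldimethylsilyloxy)-2-(3-methylbut-2-en-1-yl)cyclopropyl]ethyl}magnesium chloride | CC(C)=CC[C@@H]1C[C@]1(O[Si](C)(C)C(C)(C)C)CC[Mg]Cl | intermediate
9 | chloromagnesium enolate of 2-methyl-3-R^A-cyclopentanone (C3 as in 10) | CC(C)=CC[C@@H]1C[C@]1(O[Si](C)(C)C(C)(C)C)CC[C@@H]2CCC(O[Mg]Cl)=C2C | intermediate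
10 | (2S,3R)-2-methyl-2-(prop-2-yn-1-yl)-3-R^A-cyclopentan-1-one | CC(C)=CC[C@@H]1C[C@]1(O[Si](C)(C)C(C)(C)C)CC[C@@H]2CCC(=O)[C@@]2(C)CC#C | intermediate
11 | (2S,3R)-2-methyl-2-(prop-2-yn-1-yl)-3-R^A-5-(trifluoroacetyl)cyclopentan-1-one | CC(C)=CC[C@@H]1C[C@]1(O[Si](C)(C)C(C)(C)C)CC[C@@H]2CC(C(=O)C(F)(F)F)C(=O)[C@@]2(C)CC#C | intermediate
12 | (2S,3R)-5-diazo-2-methyl-2-(prop-2-yn-1-yl)-3-R^A-cyclopentan-1-one | CC(C)=CC[C@@H]1C[C@]1(O[Si](C)(C)C(C)(C)C)CC[C@@H]2CC(=[N+]=[N-])C(=O)[C@@]2(C)CC#C | intermediate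
13 | [(2S,3R)-2-methyl-2-(prop-2-yn-1-yl)-3-R^A-cyclobutylidene]methanone (ketene) | CC(C)=CC[C@@H]1C[C@]1(O[Si](C)(C)C(C)(C)C)CC[C@@H]2CC(=C=O)[C@@]2(C)CC#C | intermediate
14 | (2S,3R)-2-methyl-2-(prop-2-yn-1-yl)-3-R^A-cyclobutane-1-carboxylic acid (C1 epimers) | CC(C)=CC[C@@H]1C[C@]1(O[Si](C)(C)C(C)(C)C)CC[C@@H]2CC(C(=O)O)[C@@]2(C)CC#C | intermediate
15 | trilithium salt (ethane-1,1-diolate and acetylide) formed from 14 and methyllithium | [Li+].[Li+].[Li+].CC(C)=CC[C@@H]1C[C@]1(O[Si](C)(C)C(C)(C)C)CC[C@@H]2CC(C(C)([O-])[O-])[C@@]2(C)CC#[C-] | intermediate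
16 | 1-[(1S,2S,3R)-2-methyl-2-(prop-2-yn-1-yl)-3-R^A-cyclobutyl]ethan-1-one | CC(C)=CC[C@@H]1C[C@]1(O[Si](C)(C)C(C)(C)C)CC[C@@H]2C[C@H](C(C)=O)[C@@]2(C)CC#C | intermediate
17 | (1R,2S,3R)-2-methyl-1-(prop-1-en-2-yl)-2-(prop-2-yn-1-yl)-3-R^A-cyclobutane | CC(C)=CC[C@@H]1C[C@]1(O[Si](C)(C)C(C)(C)C)CC[C@@H]2C[C@H](C(C)=C)[C@@]2(C)CC#C | intermediate
18 | (E)-alkenylbis(3-methylbutan-2-yl)borane from 17 | CC(C)=CC[C@@H]1C[C@]1(O[Si](C)(C)C(C)(C)C)CC[C@@H]2C[C@H](C(C)=C)[C@@]2(C)C/C=C/B(C(C)C(C)C)C(C)C(C)C | intermediate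
19 | 3-[(1S,2R,4R)-1-methyl-2-(prop-1-en-2-yl)-4-R^A-cyclobutyl]propanal | CC(C)=CC[C@@H]1C[C@]1(O[Si](C)(C)C(C)(C)C)CC[C@@H]2C[C@H](C(C)=C)[C@@]2(C)CCC=O | intermediate
20 | methyl prop-2-enoate (methyl acrylate) | C=CC(=O)OC | starting material
21 | methyl 3-hydroxy-2-methylidene-5-[(1S,2R,4R)-1-methyl-2-(prop-1-en-2-yl)-4-R^A-cyclobutyl]pentanoate (C3 epimers) | CC(C)=CC[C@@H]1C[C@]1(O[Si](C)(C)C(C)(C)C)CC[C@@H]2C[C@H](C(C)=C)[C@@]2(C)CCC(O)C(=C)C(=O)OC | intermediate
22 | methyl 3-hydroxy-2-methylidene-5-[(1S,2R,4R)-1-methyl-2-(prop-1-en-2-yl)-4-R^B-cyclobutyl]pentanoate (C3 epimers) | CC(C)=CC[C@@H]1C[C@]1(O)CC[C@@H]2C[C@H](C(C)=C)[C@@]2(C)CCC(O)C(=C)C(=O)OC | intermediate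
23 | methyl 3-(methanesulfonyloxy)-2-methylidene-5-[(1S,2R,4R)-1-methyl-2-(prop-1-en-2-yl)-4-R^B-cyclobutyl]pentanoate | CC(C)=CC[C@@H]1C[C@]1(O)CC[C@@H]2C[C@H](C(C)=C)[C@@]2(C)CCC(OS(C)(=O)=O)C(=C)C(=O)OC | intermediate
24 | methyl (2Z)-2-(bromomethyl)-5-[(1S,2R,4R)-1-methyl-2-(prop-1-en-2-yl)-4-R^B-cyclobutyl]pent-2-enoate | CC(C)=CC[C@@H]1C[C@]1(O)CC[C@@H]2C[C@H](C(C)=C)[C@@]2(C)CC/C=C(\CBr)C(=O)OC | intermediate
25 | ethylzinc cyclopropanolate of 24 | CC(C)=CC[C@@H]1C[C@]1(O[Zn]CC)CC[C@@H]2C[C@H](C(C)=C)[C@@]2(C)CC/C=C(\CBr)C(=O)OC | intermediate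
26 | ethylzinc homoenolate (β-zincio ketone EtZn–CH2–CH(prenyl)–C(=O)–CH2CH2–cyclobutane core, bromomethyl enoate arm unchanged; prenyl-bearing carbon in the arrangement that becomes 6R) | CC[Zn]C[C@@H](CC=C(C)C)C(=O)CC[C@@H]1C[C@H](C(C)=C)[C@@]1(C)CC/C=C(\CBr)C(=O)OC | intermediate
27 | methyl 2-[(1S,4S,6R,10R,12R)-1-methyl-6-(3-methylbut-2-en-1-yl)-7-oxo-12-(prop-1-en-2-yl)bicyclo[8.2.0]dodecan-4-yl]prop-2-enoate | O=C1CC[C@@H]2C[C@H](C(=C)C)[C@@]2(C)CC[C@H](C(=C)C(=O)OC)C[C@H]1CC=C(C)C | intermediate
28 | methyl 2-[(1S,4S,6R,10R,12R)-1-methyl-7-methylidene-6-(3-methylbut-2-en-1-yl)-12-(prop-1-en-2-yl)bicyclo[8.2.0]dodecan-4-yl]prop-2-enoate | C=C1CC[C@@H]2C[C@H](C(=C)C)[C@@]2(C)CC[C@H](C(=C)C(=O)OC)C[C@H]1CC=C(C)C | intermediate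
29 | 2-[(1S,4S,6R,10R,12R)-1-methyl-7-methylidene-6-(3-methylbut-2-en-1-yl)-12-(prop-1-en-2-yl)bicyclo[8.2.0]dodecan-4-yl]prop-2-enoic acid | C=C1CC[C@@H]2C[C@H](C(=C)C)[C@@]2(C)CC[C@H](C(=C)C(=O)O)C[C@H]1CC=C(C)C | target

**Step count**

Total steps: 13. Longest linear sequence: 13 (steps 1–13; 5 enters the main line in step 3).

**Steps most likely to fail, with fallbacks**

Step 11 (macrocyclisation). The risks are attack at the CH2Br carbon (giving a twelve-membered ring), ethyl transfer from zinc, protonolysis to the open-chain ketone, oligomerisation and insufficient selectivity at C4. The fallback sets out from 24 and returns at 27. The cyclopropanol 24 is opened oxidatively with Mn(acac)3 in MeCN at 1 mM to the β-keto radical, which adds to the enoate carbon and expels a bromine atom (radical addition–fragmentation), so the ring is closed by a radical instead of an organometallic homoenolate. C4 then rests on substrate control alone. This fallback makes no compound outside the list (F0).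

Step 1 (asymmetric Kulinkovich). The β-chloro ester can eliminate to acrylate under Grignard conditions, and the chiral titanium variant gives only moderate ee. The fallback sets out from 1 and 2 and returns at 4. The ordinary Ti(OiPr)4-catalysed Kulinkovich reaction gives racemic cis-cyclopropanol, that is 4 together with its enantiomer (1R,2S)-1-(2-chloroethyl)-2-(3-methylbut-2-en-1-yl)cyclopropan-1-ol F1. The racemate is esterified with (S)-2-methoxy-2-phenylacetic acid (DCC, DMAP) to give (1S,2R)-1-(2-chloroethyl)-2-(3-methylbut-2-en-1-yl)cyclopropyl (2S)-2-methoxy-2-phenylacetate F2 and its diastereomer (1R,2S)-1-(2-chloroethyl)-2-(3-methylbut-2-en-1-yl)cyclopropyl (2S)-2-methoxy-2-phenylacetate F3. These are separated by chromatography, and methanolysis of F2 (K2CO3, MeOH) returns enantiopure 4; resolution replaces asymmetric induction.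

Step 5 (Wolff contraction to the cyclobutane). Ring strain, carbene 1,2-hydrogen shift to the cyclopentenone and ketene side reactions can lower the yield. The fallback sets out from 10 and returns at 14. Ketone 10 is converted via its silyl enol ether (LiHMDS, TMSCl; then NBS, −78 °C) into (2S,3R)-5-bromo-2-methyl-2-(prop-2-yn-1-yl)-3-R^A-cyclopentan-1-one F4. Aqueous KOH in dioxane then effects a quasi-Favorskii (semibenzilic) contraction, in which hydroxide adds to the carbonyl and the quaternary carbon shifts with loss of bromide, giving acid 14 after acidification.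

**Further compounds**

F1 | step 1 | (1R,2S)-1-(2-chloroethyl)-2-(3-methylbut-2-en-1-yl)cyclopropan-1-ol | CC(C)=CC[C@H]1C[C@@]1(O)CCCl
F2 | step 1 | (1S,2R)-1-(2-chloroethyl)-2-(3-methylbut-2-en-1-yl)cyclopropyl (2S)-2-methoxy-2-phenylacetate | CC(C)=CC[C@@H]1C[C@]1(OC(=O)[C@@H](OC)c1ccccc1)CCCl
F3 | step 1 | (1R,2S)-1-(2-chloroethyl)-2-(3-methylbut-2-en-1-yl)cyclopropyl (2S)-2-methoxy-2-phenylacetate | CC(C)=CC[C@H]1C[C@@]1(OC(=O)[C@@H](OC)c1ccccc1)CCCl
F4 | step 5 | (2S,3R)-5-bromo-2-methyl-2-(prop-2-yn-1-yl)-3-R^A-cyclopentan-1-one | CC(C)=CC[C@@H]1C[C@]1(O[Si](C)(C)C(C)(C)C)CC[C@@H]2CC(Br)C(=O)[C@@]2(C)CC#C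
F0 | step 11 | none | none
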